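The route rests on cutting the C3–CH(aryl) bond of ring F. The O–CH(4-methoxyphenyl) unit of that ring is a 4-methoxybenzyl ether of a ring D enol, and its benzylic carbon lies 1,5 to the C3 carbonyl carbon of a ring C chromane-3,4-dione. A single enantioselective Norrish–Yang photocyclisation of the mirror-symmetric spiro trione 9, which carries two such ethers on ring D, closes ring F, creates the C3 hydroxyl and fixes the spiro, C3 and benzylic stereocentres by selecting one enantiotopic arm. The untouched arm is then unmasked to an enol-dione, onto which ring P is built by Michael addition, asymmetric transfer hydrogenation and cyclodehydration.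

Key step: step 6

Labels: ring A is the dimethoxybenzo ring; ring C the chromanone ring (O1, spiro C2, C3, C4); ring D the cyclohexadienone (C1' = C2, then C2' to C6'); ring F the dihydrofuran; ring P the dihydropyran; PMB is 4-methoxybenzyl.

Assumption: the sense of induction of the chiral scandium complex in step 6 cannot be predicted with confidence; one calibration run would settle which enantiomer of the ligand is used.

Remark: the spiro carbon is R in 10 and S in 16 with unchanged geometry, because ring P raises the CIP rank of C6' above C2'. Trione 9 is to be kept dry and away from nucleophiles, since attack at C3 would release ring D as a phenol.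

Step 1
Reactants: 1 2,6-dimethoxy-1,4-benzoquinone; 2 4-methoxybenzyl alcohol
Product: 3 2,6-bis[(4-methoxybenzyl)oxy]-1,4-benzoquinone
Conditions: 2 (6 equiv), KOt-Bu (10 mol %), 4 Å MS, THF, 0 °C to rt
Reagents that add atoms: none
Why: Alkoxy exchange on an alkoxyquinone (vinylogous transesterification): the 4-methoxybenzyl alkoxide adds to C2 and C6, each the β-carbon of an enone ending at C4, methoxide is expelled, and the sieves bind the methanol so that the equilibrium moves to 3.

Step 2
Reactants: 4 2-fluoro-4,6-dimethoxybenzaldehyde
Product: 5 2-ethynyl-1-fluoro-3,5-dimethoxybenzene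
Conditions: dimethyl (1-diazo-2-oxopropyl)phosphonate (1.3 equiv), K2CO3 (2 equiv), MeOH, 0 °C to rt
Reagents that add atoms: dimethyl (1-diazo-2-oxopropyl)phosphonate, CC(=O)C(=[N+]=[N-])P(=O)(OC)OC
Why: Seyferth–Gilbert homologation in the Ohira–Bestmann form: methanolysis frees the diazomethylphosphonate anion, which adds to the aldehyde, and loss of phosphate and nitrogen with a 1,2-hydride shift gives the terminal alkyne under conditions too mild to displace the aryl fluoride.

Step 3
Reactants: 5 2-ethynyl-1-fluoro-3,5-dimethoxybenzene; 3 2,6-bis[(4-methoxybenzyl)oxy]-1,4-benzoquinone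
Product: 7 4-[(2-fluoro-4,6-dimethoxyphenyl)ethynyl]-4-hydroxy-3,5-bis[(4-methoxybenzyl)oxy]cyclohexa-2,5-dien-1-one, via lithium acetylide 6 (not isolated)
Conditions: n-BuLi (1.05 equiv), THF, −78 °C; then 3, −78 °C; AcOH, −78 °C
Reagents that add atoms: none
Why: 1,2-Addition of an alkynyllithium to a quinone: the C1 carbonyl of 3 is the only one not deactivated by vinylogous ester resonance (C4 is β to both alkoxy groups), so the slim acetylide attacks there and gives the quinol with the oxygen pattern of ring D; no stereocentre arises because the mirror plane is kept.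

Step 4
Reactants: 7 4-[(2-fluoro-4,6-dimethoxyphenyl)ethynyl]-4-hydroxy-3,5-bis[(4-methoxybenzyl)oxy]cyclohexa-2,5-dien-1-one
Product: 8 1-(2-fluoro-4,6-dimethoxyphenyl)-2-{1-hydroxy-2,6-bis[(4-methoxybenzyl)oxy]-4-oxocyclohexa-2,5-dien-1-yl}ethane-1,2-dione
Conditions: PdCl2 (10 mol %), DMSO, 100 °C
Reagents that add atoms: dimethyl sulfoxide, CS(C)=O
Why: Palladium-catalysed oxidation of an internal aryl alkyne to a 1,2-dione with DMSO as oxygen donor (oxypalladation and Kornblum-type loss of Me2S, twice), a water-free and base-free method that should leave electron-rich arenes, benzyl ethers and the free hydroxyl alone; the product has no enolisable position.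

Step 5
Reactants: 8 1-(2-fluoro-4,6-dimethoxyphenyl)-2-{1-hydroxy-2,6-bis[(4-methoxybenzyl)oxy]-4-oxocyclohexa-2,5-dien-1-yl}ethane-1,2-dione
Product: 9 5,7-dimethoxy-2',6'-bis[(4-methoxybenzyl)oxy]spiro[chromane-2,1'-cyclohexa-2',5'-diene]-3,4,4'-trione (achiral; mirror plane through ring C)
Conditions: NaH (1.1 equiv), THF–DMF (4:1), 0 °C to rt; pH 5 phosphate buffer, 0 °C
Reagents that add atoms: none
Why: Intramolecular nucleophilic aromatic substitution (addition–elimination closing six-membered ring C): the tertiary alkoxide attacks the fluorine-bearing carbon ortho to the aroyl carbonyl, the Meisenheimer intermediate is stabilised by the 1,2-dione, both methoxy groups are meta to fluorine, and a non-nucleophilic hydride base with buffered work-up avoids attack at the electrophilic C3 carbonyl.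

Step 6
Reactants: 9 5,7-dimethoxy-2',6'-bis[(4-methoxybenzyl)oxy]spiro[chromane-2,1'-cyclohexa-2',5'-diene]-3,4,4'-trione
Product: 10 PMB enol ether of the C/D/F tricycle (spiro carbon R, C3 R, benzylic carbon S): 3-hydroxy-5,7-dimethoxychroman-4-one whose C2 is the spiro carbon of a 4'-oxocyclohexa-2',5'-diene, with O–CH(4-methoxyphenyl) bridging C2' and C3 (ring F, cis-fused to ring C, hydroxyl and aryl cis) and OPMB on C6'
Conditions: Sc(OTf)3 (20 mol %), 2,6-bis(4-phenyl-4,5-dihydrooxazol-2-yl)pyridine (24 mol %, the one enantiomer that gives 10), 4 Å MS, CH2Cl2, −40 °C, 450 nm LEDs, Ar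
Reagents that add atoms: none
Why: Proposed new method: 450 nm light excites only the scandium-chelated 1,2-dione (the ring D dienone is transparent there, so its own photorearrangement is avoided), the C3 carbonyl oxygen takes a benzylic hydrogen from one OCH2Ar arm over a seven-membered array (directly, or by electron transfer from the anisyl ring followed by proton transfer), and the ketyl/benzyl 1,5-biradical recombines to the C3–CH(aryl) bond. The closest known reaction type is the racemic Norrish–Yang cyclisation of 2-benzyloxyaryl ketones and β-alkoxy ketones to 3-hydroxydihydrofurans by δ-hydrogen abstraction; chiral Lewis acids are known to steer excited-state enones but not this hydrogen abstraction, hence the label. Ring F closes by recombination of the 1,5-biradical, a five-membered closure that can only be cis-fused to ring C. The spiro carbon becomes stereogenic through the choice between the two enantiotopic arms, made by the C2-symmetric pybox ligand on the chelating metal; C3 follows from that choice because the new bond must form on the side of the reacting arm; the benzylic carbon is set during recombination, the anisyl group turning away from the C4 carbonyl and ring A and so ending cis to the new hydroxyl. The step needs site selectivity between the two dione oxygens, secured by the shorter reach of the C3 oxygen (the C4 oxygen would need an eight-membered array and a six-membered closure), and a silent background reaction, for which low temperature and the stronger absorption of the complex are relied on.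

Step 7
Reactants: 10 PMB enol ether of the C/D/F tricycle
Product: 11 enol-dione of the C/D/F tricycle (10 without its PMB group, drawn as the 6'-hydroxy-4'-oxo tautomer; core configuration unchanged)
Conditions: TFA (10 equiv), pentamethylbenzene (3 equiv), CH2Cl2, 0 °C
Reagents that add atoms: none
Why: Acidolysis of a 4-methoxybenzyl vinylogous ester (SN1 loss of the 4-methoxybenzyl cation from an enol of pKa near 5, Friedel–Crafts capture by pentamethylbenzene); the ring F ether should be spared because its benzylic carbon bears the electron-poor C3 and any ionisation there would simply reclose, and no stereocentre is touched.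

Step 8
Reactants: 11 enol-dione of the C/D/F tricycle; 12 3-chloro-1-(4-methoxyphenyl)propan-1-one
Product: 14 5'-[3-(4-methoxyphenyl)-3-oxopropyl] derivative of 11, via aryl vinyl ketone 13 (not isolated)
Conditions: 12 (1.05 equiv), Et3N (2.2 equiv), MeCN, 0 °C to rt; aq. citric acid
Reagents that add atoms: none
Why: Michael addition of a cyclic 1,3-dione to an aryl vinyl ketone released from its β-chloro ketone by E1cB elimination: C5' is the only carbon between two carbonyls (C3' belongs to the ring F vinylogous ester and is not acidic), O-addition is reversible, one equivalent of acceptor limits double addition, and as its ammonium enolate ring D is not prone to retro-aldol aromatisation; no stereocentre forms.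

Step 9
Reactants: 14 5'-[3-(4-methoxyphenyl)-3-oxopropyl] derivative of 11
Product: 16 target CNP0251458.1 (spiro carbon S; C3 R; ring F benzylic carbon S; ring P benzylic carbon R), via benzylic (R)-carbinol 15 (not isolated)
Conditions: RuCl[(R,R)-TsDPEN](p-cymene) (2 mol %), HCO2H–Et3N (5:2), EtOAc, 30 °C; then PPTS (20 mol %), CH2Cl2, rt
Reagents that add atoms: none
Why: Noyori–Ikariya asymmetric transfer hydrogenation sets the ring P stereocentre under catalyst control (the (R,R)-catalyst should give the (R)-carbinol, as with acetophenone, while the hindered, electron-rich C4 ketone and the vinylogous acid are inert), and mild acid then closes ring P by hemiketalisation at C6', the dione carbonyl that is not part of the ring F vinylogous ester, and loss of water (cyclodehydration), with the carbinol C–O bond and hence its configuration retained.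

Compound list
1 | 2,6-dimethoxy-1,4-benzoquinone | COC1=CC(=O)C=C(OC)C1=O | starting material
2 | 4-methoxybenzyl alcohol | COc1ccc(CO)cc1 | starting material
3 | 2,6-bis[(4-methoxybenzyl)oxy]-1,4-benzoquinone | COc1ccc(COC2=CC(=O)C=C(OCc3ccc(OC)cc3)C2=O)cc1 | intermediate
4 | 2-fluoro-4,6-dimethoxybenzaldehyde | COc1cc(F)c(C=O)c(OC)c1 | starting material
5 | 2-ethynyl-1-fluoro-3,5-dimethoxybenzene | COc1cc(F)c(C#C)c(OC)c1 | intermediate
6 | lithium (2-fluoro-4,6-dimethoxyphenyl)acetylide (not isolated) | COc1cc(F)c(C#C[Li])c(OC)c1 | intermediate
7 | 4-[(2-fluoro-4,6-dimethoxyphenyl)ethynyl]-4-hydroxy-3,5-bis[(4-methoxybenzyl)oxy]cyclohexa-2,5-dien-1-one | COc1ccc(COC2=CC(=O)C=C(OCc3ccc(OC)cc3)C2(O)C#Cc4c(F)cc(OC)cc4OC)cc1 | intermediate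
8 | 1-(2-fluoro-4,6-dimethoxyphenyl)-2-{1-hydroxy-2,6-bis[(4-methoxybenzyl)oxy]-4-oxocyclohexa-2,5-dien-1-yl}ethane-1,2-dione | COc1ccc(COC2=CC(=O)C=C(OCc3ccc(OC)cc3)C2(O)C(=O)C(=O)c4c(F)cc(OC)cc4OC)cc1 | intermediate
9 | 5,7-dimethoxy-2',6'-bis[(4-methoxybenzyl)oxy]spiro[chromane-2,1'-cyclohexa-2',5'-diene]-3,4,4'-trione (achiral precursor of the key step) | COc1ccc(COC2=CC(=O)C=C(OCc3ccc(OC)cc3)C24Oc3cc(OC)cc(OC)c3C(=O)C4=O)cc1 | intermediate
10 | PMB enol ether of the C/D/F tricycle (spiro carbon R, C3 R, ring F benzylic carbon S; ring F cis-fused to ring C; 3-OH and 4-methoxyphenyl cis; OPMB on C6') | C3=C(OCc6ccc(OC)cc6)[C@]24Oc5cc(OC)cc(OC)c5C(=O)[C@@]2(O)[C@H](c2ccc(OC)cc2)OC4=CC3=O | intermediate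
11 | enol-dione of the C/D/F tricycle (6'-hydroxy-4'-oxo tautomer; core configuration as in 10) | C3=C(O)[C@]24Oc5cc(OC)cc(OC)c5C(=O)[C@@]2(O)[C@H](c2ccc(OC)cc2)OC4=CC3=O | intermediate
12 | 3-chloro-1-(4-methoxyphenyl)propan-1-one | COc1ccc(C(=O)CCCl)cc1 | starting material
13 | 1-(4-methoxyphenyl)prop-2-en-1-one (not isolated) | COc1ccc(C(=O)C=C)cc1 | intermediate
14 | 5'-[3-(4-methoxyphenyl)-3-oxopropyl] derivative of 11 (core configuration as in 10) | COc1ccc(C(=O)CCC3=C(O)[C@]24Oc5cc(OC)cc(OC)c5C(=O)[C@@]2(O)[C@H](c2ccc(OC)cc2)OC4=CC3=O)cc1 | intermediate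
15 | 5'-[(3R)-3-hydroxy-3-(4-methoxyphenyl)propyl] derivative of 11 (not isolated; core configuration as in 10) | COc1ccc([C@H](O)CCC3=C(O)[C@]24Oc5cc(OC)cc(OC)c5C(=O)[C@@]2(O)[C@H](c2ccc(OC)cc2)OC4=CC3=O)cc1 | intermediate
16 | CNP0251458.1 (spiro carbon S, C3 R, ring F benzylic carbon S, ring P benzylic carbon R) | COc1ccc([C@H]2CCC3=C(O2)[C@]24Oc5cc(OC)cc(OC)c5C(=O)[C@@]2(O)[C@H](c2ccc(OC)cc2)OC4=CC3=O)cc1 | target

Total step count: 9 steps.
Longest linear sequence: 8 steps (4 to 16 through steps 2 to 9; the arm from 1 through steps 1 and 3 to 9 is equally long).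

Steps most likely to fail

1. Step 6. The choice between the two enantiotopic ether arms may be poor, for two reasons: the Lewis acid may bind the more basic ring D carbonyl (a doubly vinylogous carbonate) instead of chelating the dione, or unbound 9 may absorb and cyclise without control. The Lewis acid may also trigger loss of a PMB group or release of ring D as a phenol. The fallback sets out from 9 and uses the plain Norrish–Yang cyclisation, a known reaction type: irradiation at 450 nm in degassed CH2Cl2 without any additive should give 10 together with the enantiomer of 10 F1. Preparative chromatography on a chiral stationary phase (amylose tris(3,5-dimethylphenylcarbamate), supercritical CO2–MeOH) then separates the two, and the route is rejoined at 10.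

2. Step 4. Oxygen transfer to the hindered alkyne next to the quinol carbon may be slow at a temperature at which the quinol or its PMB enol ethers decompose, or the palladium may divert the propargylic alcohol into side reactions. The fallback sets out from 7 and reaches the dione by way of an alkene. Semi-hydrogenation (H2, Pd/CaCO3 poisoned with Pb(OAc)2, quinoline, EtOAc) should give the (Z)-styryl quinol F2. Dihydroxylation of this alkene, the only one not conjugated to a carbonyl (OsO4 cat., NMO, acetone–water), should give the triol F3. Swern oxidation of both secondary carbinols ((COCl)2, DMSO, Et3N, CH2Cl2, −78 °C) then returns to the route at 8.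

3. Step 9. The carbinol may close on the C4' carbonyl, which would give the linearly conjugated regioisomer of ring D. Acid may ionise the 4-methoxybenzylic carbinol with loss of configuration, and the keto form may dehydrate to a 4H-pyran before it is reduced. The fallback sets out from 14 and forms the other C–O bond of ring P. Transfer hydrogenation with RuCl[(S,S)-TsDPEN](p-cymene) in HCO2H–Et3N should give the (S)-carbinol epimer of 15 F4, isolated by neutral work-up. Intramolecular Mitsunobu etherification (PPh3, DIAD, THF, 0 °C) then lets the enol oxygen displace the activated carbinol with inversion under neutral conditions, and the route is rejoined at 16.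

Further compounds
F1 | step 6 | enantiomer of 10 | C3=C(OCc6ccc(OC)cc6)[C@@]24Oc5cc(OC)cc(OC)c5C(=O)[C@]2(O)[C@@H](c2ccc(OC)cc2)OC4=CC3=O
F2 | step 4 | 4-[(Z)-2-(2-fluoro-4,6-dimethoxyphenyl)ethenyl]-4-hydroxy-3,5-bis[(4-methoxybenzyl)oxy]cyclohexa-2,5-dien-1-one | COc1ccc(COC2=CC(=O)C=C(OCc3ccc(OC)cc3)C2(O)/C=C\c4c(F)cc(OC)cc4OC)cc1
F3 | step 4 | 4-[2-(2-fluoro-4,6-dimethoxyphenyl)-1,2-dihydroxyethyl]-4-hydroxy-3,5-bis[(4-methoxybenzyl)oxy]cyclohexa-2,5-dien-1-one (racemic, relative configuration from syn addition to the Z-alkene, one enantiomer drawn) | COc1ccc(COC2=CC(=O)C=C(OCc3ccc(OC)cc3)C2(O)[C@H](O)[C@H](O)c4c(F)cc(OC)cc4OC)cc1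
F4 | step 9 | 5'-[(3S)-3-hydroxy-3-(4-methoxyphenyl)propyl] derivative of 11 (carbinol epimer of 15) | COc1ccc([C@@H](O)CCC3=C(O)[C@]24Oc5cc(OC)cc(OC)c5C(=O)[C@@]2(O)[C@H](c2ccc(OC)cc2)OC4=CC3=O)cc1
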